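**Plan**
1. The last cut is the O8–benzyl bond. The main cut opens ring A at C5–C4a and C8–C8a, a Diels–Alder/aromatisation between the C5=C6 bond of a 2-aryl-3-methoxy-5-(phenylsulfinyl)-4-pyranone and a 4-benzyloxy-1,3-dimethoxy-1-silyloxybutadiene.
2. Enabling feature: ring A carries oxygen on C5, C7 and C8 and hydrogen on C6, all on the four carbons outside the C4a=C8a edge it shares with the pyranone ring C. This is the pattern of a 1,1,3,4-tetraoxygenated butadiene.
3. Ring C is cut at C2–C3 (enolate aroylation), O1–C6 (cyclisation), C5–C6 (aminomethylenation) and C4–C5 (Weinreb ketone synthesis). Sulfur is in place from the first step, so nothing has to be halogenated beside the electron-rich ring B.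
4. Forward: ring B arrives intact as the aroyl chloride, ring C is assembled in steps 1–5, the diene in steps 6–8, ring A closes in step 9, and debenzylation ends the route in step 10.
5. Stereochemistry: the target has no stereocentre. The sulfoxide is used racemic and every sp3 centre of the cycloadduct is erased on aromatisation.

Key step: step 9

Remark: the diene is taken with the benzyloxy group anti to C2 (3Z by the sequence rules), the geometry expected from γ-deprotonation and the one that can reach the s-cis form; its ketene-acetal geometry and the enaminone geometry are uncontrolled and without consequence.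

**Step 1**
Reactants: 1 thioanisole (methyl phenyl sulfide); 2 N,2-dimethoxy-N-methylacetamide
Product: 4 1-methoxy-3-(phenylsulfanyl)propan-2-one, via (phenylsulfanyl)methyllithium 3 (not isolated)
Conditions: n-BuLi, DABCO, THF, 0 °C; then 2, −78 → 0 °C; H2O
Reagents that add atoms: none
Why: Sulfur-directed α-lithiation of thioanisole followed by Weinreb ketone synthesis should stop at the ketone because the chelated tetrahedral adduct persists until quench, which also keeps the acidic α-sulfanyl ketone out of reach of the organolithium.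

**Step 2**
Reactants: 4 1-methoxy-3-(phenylsulfanyl)propan-2-one; 5 N,N-dimethylformamide dimethyl acetal
Product: 6 (3Z)-4-(dimethylamino)-1-methoxy-3-(phenylsulfanyl)but-3-en-2-one
Conditions: 5 (1.2 equiv), toluene, 90 °C
Reagents that add atoms: none
Why: Condensation of an active methylene with an amide acetal (enaminone formation) should occur at the CH2 flanked by carbonyl and sulfur, by far the more acidic of the two α-positions, which installs the future C6 with a leaving group on it.

**Step 3**
Reactants: 7 2,3,4-trimethoxybenzoic acid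
Product: 8 2,3,4-trimethoxybenzoyl chloride
Conditions: (COCl)2, DMF (cat.), CH2Cl2, 0 °C → rt
Reagents that add atoms: oxalyl chloride, O=C(Cl)C(=O)Cl
Why: Acid chloride formation through the catalytic Vilsmeier-type chloroiminium species is routine and leaves aryl methyl ethers untouched.

**Step 4**
Reactants: 6 (3Z)-4-(dimethylamino)-1-methoxy-3-(phenylsulfanyl)but-3-en-2-one; 8 2,3,4-trimethoxybenzoyl chloride
Product: 11 3-methoxy-5-(phenylsulfanyl)-2-(2,3,4-trimethoxyphenyl)-4H-pyran-4-one, via lithium enolate 9 (not isolated), via diketone 10 (not isolated)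
Conditions: 6 (2 equiv), LiN(SiMe3)2 (2 equiv), THF, −78 °C; 8 (1 equiv), −78 → −20 °C; AcOH; then CF3CO2H, CH2Cl2, rt
Reagents that add atoms: none
Why: Acylation of the α'-lithium enolate of a β-amino enone by an aroyl chloride, followed by acid-induced 6-endo addition–elimination of the enol oxygen at the aminomethylene carbon with loss of dimethylamine, is an established 4-pyranone synthesis, and here the sulfur-bearing α-carbon is blocked so that only the methoxymethylene can enolise and become C3.

**Step 5**
Reactants: 11 3-methoxy-5-(phenylsulfanyl)-2-(2,3,4-trimethoxyphenyl)-4H-pyran-4-one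
Product: 12 3-methoxy-5-(phenylsulfinyl)-2-(2,3,4-trimethoxyphenyl)-4H-pyran-4-one (racemic at sulfur)
Conditions: mCPBA (1.0 equiv), CH2Cl2, −78 → −20 °C; aq. NaHCO3
Reagents that add atoms: mCPBA (3-chloroperoxybenzoic acid), O=C(OO)c1cccc(Cl)c1
Why: Sulfide-to-sulfoxide oxidation with one equivalent of peracid at low temperature should stop before the sulfone and leave the electron-poor pyranone double bonds and the aryl ethers alone; the new sulfur stereocentre is formed racemic, which is irrelevant because sulfur is expelled in step 9.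

**Step 6**
Reactants: 13 methyl 4-chloro-3-oxobutanoate (methyl 4-chloroacetoacetate); 14 benzyl alcohol
Product: 16 methyl 4-(benzyloxy)-3-oxobutanoate, via sodium benzyloxide 15 (not isolated)
Conditions: NaH (2.2 equiv), 14, THF, 0 °C; then 13, 0 °C → rt; aq. HCl
Reagents that add atoms: none
Why: Williamson ether synthesis in which preformed sodium benzyloxide displaces the primary chloride while the β-keto ester sits as its sodium enolate, which shields the ester from transesterification and Claisen self-condensation.

**Step 7**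
Reactants: 16 methyl 4-(benzyloxy)-3-oxobutanoate
Product: 18 methyl (2E)-4-(benzyloxy)-3-methoxybut-2-enoate, via dimethyl ketal 17 (not isolated)
Conditions: HC(OMe)3 (3 equiv), H2SO4 (cat.), rt; then TsOH (cat.), 110 °C, reduced pressure (MeOH removed)
Reagents that add atoms: trimethyl orthoformate, COC(OC)OC
Why: Acid-catalysed ketalisation by the orthoformate and thermal loss of methanol (enol ether formation) should give the conjugated β-methoxy enoate as the thermodynamically preferred E isomer, the benzyl ether being stable to catalytic acid.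

**Step 8**
Reactants: 18 methyl (2E)-4-(benzyloxy)-3-methoxybut-2-enoate
Product: 20 {[(3Z)-4-(benzyloxy)-1,3-dimethoxybuta-1,3-dien-1-yl]oxy}trimethylsilane, via lithium dienolate 19 (not isolated)
Conditions: LiN(iPr)2 (LDA), THF, −78 °C; Me3SiCl, −78 °C → rt; pentane, filtration, evaporation; used crude
Reagents that add atoms: chlorotrimethylsilane, C[Si](C)(C)Cl
Why: Kinetic γ-deprotonation of the β-methoxy enoate, whose CH2OBn group is cis to the ester, and O-silylation of the extended enolate is the standard preparation of 1-alkoxy-1-silyloxy-3-methoxybutadienes (vinylketene acetal formation), and the benzyloxy group is expected to settle anti to C2.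

**Step 9**
Reactants: 12 3-methoxy-5-(phenylsulfinyl)-2-(2,3,4-trimethoxyphenyl)-4H-pyran-4-one; 20 {[(3Z)-4-(benzyloxy)-1,3-dimethoxybuta-1,3-dien-1-yl]oxy}trimethylsilane
Product: 23 8-(benzyloxy)-5-hydroxy-3,7-dimethoxy-2-(2,3,4-trimethoxyphenyl)-4H-chromen-4-one, via cycloadduct 21 (not isolated), via 5,8-dihydrochromenone ketal 22 (not isolated)
Conditions: 20 (3 equiv), toluene, rt → 80 °C; then 1 M HCl, THF, rt
Reagents that add atoms: none
Why: Proposed new method: a monocyclic 5-sulfinyl-4-pyranone has not been used as the dienophile, the closest known reactions being the cycloaddition–elimination benzannulations of 1-alkoxy-1-silyloxy-3-oxygenated butadienes with halo- and sulfinylquinones and the Diels–Alder additions of 3-sulfinyl- and 3-acylchromones across C2=C3. The diene 20 is most nucleophilic at its benzyloxy-bearing terminus C4 and the pyranone 12 most electrophilic at C6, β to both the ketone and the sulfinyl group, so an asynchronous [4+2] addition (in the stepwise limit a vinylogous Mukaiyama–Michael addition followed by 6-(enolexo)-exo-trig closure of the α-sulfinyl enolate onto the oxocarbenium carbon) should form C8–C8a and C5–C4a and close ring A as a six-membered carbocycle on the C5=C6 edge of ring C. Suprafacial addition leaves the sulfinyl group on C4a and the hydrogen on C8a cis in adduct 21, so the α-sulfinyl ketone can lose benzenesulfenic acid by thermal syn elimination and restore C4a=C8a in 22. Acid then ionises the methyl silyl ketal at C5 and loss of the C8 proton aromatises ring A, releasing the C5 oxygen as the chelated phenol, while the C8 oxygen must stay as the benzyl ether because no hydrogen remains on C8a or C5 for its elimination. No stereocentre survives, the centres at C4a, C5, C8, C8a and sulfur all being erased, so only the cis fusion set by the cycloaddition matters and only for the elimination. The selectivity needed is regiochemical (C8 oxygen next to O1, C5 oxygen peri to the C4 carbonyl) and is secured by the matched polarisation of the two partners, with the other enone terminus of the pyranone, C2, blocked by the aryl group.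

**Step 10**
Reactants: 23 8-(benzyloxy)-5-hydroxy-3,7-dimethoxy-2-(2,3,4-trimethoxyphenyl)-4H-chromen-4-one
Product: 24 5,8-dihydroxy-3,7-dimethoxy-2-(2,3,4-trimethoxyphenyl)-4H-chromen-4-one (5,8-dihydroxy-3,7,2',3',4'-pentamethoxyflavone)
Conditions: H2 (1 atm), 10% Pd/C, EtOAc–MeOH (degassed), rt
Reagents that add atoms: none
Why: Catalytic hydrogenolysis of the aryl benzyl ether should free the C8 phenol without touching the tetrasubstituted C2=C3 bond or the methyl ethers, and oxygen is excluded because the product is a para-hydroquinone.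

**Compound list**
1 | thioanisole (methyl phenyl sulfide) | CSc1ccccc1 | starting material
2 | N,2-dimethoxy-N-methylacetamide | COCC(=O)N(C)OC | starting material
3 | (phenylsulfanyl)methyllithium | [Li]CSc1ccccc1 | intermediate
4 | 1-methoxy-3-(phenylsulfanyl)propan-2-one | COCC(=O)CSc1ccccc1 | intermediate
5 | N,N-dimethylformamide dimethyl acetal (1,1-dimethoxy-N,N-dimethylmethanamine) | COC(OC)N(C)C | starting material
6 | (3Z)-4-(dimethylamino)-1-methoxy-3-(phenylsulfanyl)but-3-en-2-one (amino group anti to the carbonyl) | COCC(=O)/C(Sc1ccccc1)=C/N(C)C | intermediate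
7 | 2,3,4-trimethoxybenzoic acid | COc1ccc(C(=O)O)c(OC)c1OC | starting material
8 | 2,3,4-trimethoxybenzoyl chloride | COc1ccc(C(=O)Cl)c(OC)c1OC | intermediate
9 | lithium (1Z,3Z)-4-(dimethylamino)-1-methoxy-3-(phenylsulfanyl)buta-1,3-dien-2-olate (chelated enolate) | CN(C)/C=C(\Sc1ccccc1)/C(O[Li])=C/OC | intermediate
10 | (4Z)-5-(dimethylamino)-2-methoxy-4-(phenylsulfanyl)-1-(2,3,4-trimethoxyphenyl)pent-4-ene-1,3-dione (racemic at C2, enolisable) | COc1ccc(C(=O)C(OC)C(=O)/C(Sc2ccccc2)=C/N(C)C)c(OC)c1OC | intermediate
11 | 3-methoxy-5-(phenylsulfanyl)-2-(2,3,4-trimethoxyphenyl)-4H-pyran-4-one | COc1ccc(-c2occ(Sc3ccccc3)c(=O)c2OC)c(OC)c1OC | intermediate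
12 | 3-methoxy-5-(phenylsulfinyl)-2-(2,3,4-trimethoxyphenyl)-4H-pyran-4-one (racemic at sulfur) | COc1ccc(-c2occ(S(=O)c3ccccc3)c(=O)c2OC)c(OC)c1OC | intermediate
13 | methyl 4-chloro-3-oxobutanoate | COC(=O)CC(=O)CCl | starting material
14 | benzyl alcohol | OCc1ccccc1 | starting material
15 | sodium benzyloxide | [Na+].[O-]Cc1ccccc1 | intermediate
16 | methyl 4-(benzyloxy)-3-oxobutanoate | COC(=O)CC(=O)COCc1ccccc1 | intermediate
17 | methyl 4-(benzyloxy)-3,3-dimethoxybutanoate | COC(=O)CC(OC)(OC)COCc1ccccc1 | intermediate
18 | methyl (2E)-4-(benzyloxy)-3-methoxybut-2-enoate | COC(=O)/C=C(/OC)COCc1ccccc1 | intermediate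
19 | lithium (3Z)-4-(benzyloxy)-1,3-dimethoxybuta-1,3-dien-1-olate (C1=C2 geometry undefined) | [Li]OC(OC)=C/C(OC)=C/OCc1ccccc1 | intermediate
20 | {[(3Z)-4-(benzyloxy)-1,3-dimethoxybuta-1,3-dien-1-yl]oxy}trimethylsilane (C1=C2 geometry undefined) | COC(O[Si](C)(C)C)=C/C(OC)=C/OCc1ccccc1 | intermediate
21 | 8-(benzyloxy)-3,5,7-trimethoxy-4a-(phenylsulfinyl)-2-(2,3,4-trimethoxyphenyl)-5-[(trimethylsilyl)oxy]-4a,5,8,8a-tetrahydro-4H-chromen-4-one (racemic, one enantiomer drawn; sulfinyl on C4a and H on C8a cis; C5, C8 and sulfur as mixtures) | COc1ccc(C2=C(OC)C(=O)[C@]3(S(=O)c4ccccc4)C(OC)(O[Si](C)(C)C)C=C(OC)C(OCc4ccccc4)[C@@H]3O2)c(OC)c1OC | intermediate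
22 | 8-(benzyloxy)-3,5,7-trimethoxy-2-(2,3,4-trimethoxyphenyl)-5-[(trimethylsilyl)oxy]-5,8-dihydro-4H-chromen-4-one (C5 and C8 as mixtures) | COc1ccc(-c2oc3c(c(=O)c2OC)C(OC)(O[Si](C)(C)C)C=C(OC)C3OCc2ccccc2)c(OC)c1OC | intermediate
23 | 8-(benzyloxy)-5-hydroxy-3,7-dimethoxy-2-(2,3,4-trimethoxyphenyl)-4H-chromen-4-one | COc1ccc(-c2oc3c(OCc4ccccc4)c(OC)cc(O)c3c(=O)c2OC)c(OC)c1OC | intermediate
24 | 5,8-dihydroxy-3,7-dimethoxy-2-(2,3,4-trimethoxyphenyl)-4H-chromen-4-one | COc1ccc(-c2oc3c(O)c(OC)cc(O)c3c(=O)c2OC)c(OC)c1OC | target

**Count and risks**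
Total steps: 10. Longest linear sequence: 6 steps (1, 2, 4, 5, 9, 10); the diene branch (6, 7, 8) and step 3 join it.

Step 9. The C5=C6 bond of the pyranone may be too weakly electrophilic. The diene would then be consumed first by hydrolysis, by silyl transfer to the sulfoxide oxygen (Pummerer-type chemistry) or by the benzenesulfenic acid that is released. The fallback uses known flavone chemistry, closes ring C last and oxygenates C8 late; it sets out from 8 and returns at 24. The lithium polyanion of commercial 2-methoxy-1-(2,4,6-trihydroxyphenyl)ethan-1-one (LiN(SiMe3)2, THF, −78 °C) is C-aroylated with 8 to give 2-methoxy-1-(2,3,4-trimethoxyphenyl)-3-(2,4,6-trihydroxyphenyl)propane-1,3-dione F1. H2SO4 in AcOH at 95 °C cyclodehydrates it (Baker–Venkataraman-type flavone synthesis) to 5,7-dihydroxy-3-methoxy-2-(2,3,4-trimethoxyphenyl)-4H-chromen-4-one F2. Me2SO4 (1 equiv) and K2CO3 in acetone methylate the unchelated 7-hydroxyl to give 5-hydroxy-3,7-dimethoxy-2-(2,3,4-trimethoxyphenyl)-4H-chromen-4-one F3. Elbs persulfate oxidation (K2S2O8, aqueous KOH, pyridine) attacks C8, para to the 5-phenoxide, to give potassium 5-hydroxy-3,7-dimethoxy-4-oxo-2-(2,3,4-trimethoxyphenyl)-4H-chromen-8-yl sulfate F4, and hydrolysis (aqueous HCl, Na2SO3, 80 °C) gives 24.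

Step 4. The enolate may be acylated on oxygen, or the hindered ortho-substituted aroyl chloride may react so slowly that proton transfer to the product diketone dominates. The fallback replaces acylation by aldol addition and oxidation; it sets out from 6 and returns at 10. Enolate 9 is added to commercial 2,3,4-trimethoxybenzaldehyde (THF, −78 °C) to give 5-(dimethylamino)-1-hydroxy-2-methoxy-4-(phenylsulfanyl)-1-(2,3,4-trimethoxyphenyl)pent-4-en-3-one F5 as a diastereomer mixture. Oxidation of the secondary alcohol with Dess–Martin periodinane (NaHCO3, CH2Cl2) gives 10, which is cyclised with CF3CO2H as in step 4 to 11.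

Step 8. The γ-deprotonation may be incomplete or accompanied by attack of the amide base at the ester, and the mixed silyl ketene acetal may be lost by hydrolysis or C-silylation during isolation. The fallback uses a 1,3-bis(silyloxy) diene and methylates O7 after the annulation; it sets out from 16 and returns at 23. Keto ester 16 is silylated (Et3N, Me3SiCl, hexane, rt) to methyl 4-(benzyloxy)-3-[(trimethylsilyl)oxy]but-2-enoate F6. LiN(iPr)2 and Me3SiCl at −78 °C then give (3Z)-4-(benzyloxy)-1-methoxy-1,3-bis[(trimethylsilyl)oxy]buta-1,3-diene F7, a diene class documented for 4-alkoxyacetoacetates. Cycloaddition–aromatisation with 12 under the conditions of step 9 should give 8-(benzyloxy)-5,7-dihydroxy-3-methoxy-2-(2,3,4-trimethoxyphenyl)-4H-chromen-4-one F8, and Me2SO4 (1 equiv), K2CO3 in acetone methylates the unchelated 7-hydroxyl to give 23.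

**Further compounds**
F1 | step 9 | 2-methoxy-1-(2,3,4-trimethoxyphenyl)-3-(2,4,6-trihydroxyphenyl)propane-1,3-dione | COc1ccc(C(=O)C(OC)C(=O)c2c(O)cc(O)cc2O)c(OC)c1OC
F2 | step 9 | 5,7-dihydroxy-3-methoxy-2-(2,3,4-trimethoxyphenyl)-4H-chromen-4-one | COc1ccc(-c2oc3cc(O)cc(O)c3c(=O)c2OC)c(OC)c1OC
F3 | step 9 | 5-hydroxy-3,7-dimethoxy-2-(2,3,4-trimethoxyphenyl)-4H-chromen-4-one | COc1ccc(-c2oc3cc(OC)cc(O)c3c(=O)c2OC)c(OC)c1OC
F4 | step 9 | potassium 5-hydroxy-3,7-dimethoxy-4-oxo-2-(2,3,4-trimethoxyphenyl)-4H-chromen-8-yl sulfate | COc1ccc(-c2oc3c(OS(=O)(=O)[O-])c(OC)cc(O)c3c(=O)c2OC)c(OC)c1OC.[K+]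
F5 | step 4 | 5-(dimethylamino)-1-hydroxy-2-methoxy-4-(phenylsulfanyl)-1-(2,3,4-trimethoxyphenyl)pent-4-en-3-one | COc1ccc(C(O)C(OC)C(=O)/C(Sc2ccccc2)=C/N(C)C)c(OC)c1OC
F6 | step 8 | methyl 4-(benzyloxy)-3-[(trimethylsilyl)oxy]but-2-enoate (E/Z mixture) | COC(=O)C=C(O[Si](C)(C)C)COCc1ccccc1
F7 | step 8 | (3Z)-4-(benzyloxy)-1-methoxy-1,3-bis[(trimethylsilyl)oxy]buta-1,3-diene | COC(O[Si](C)(C)C)=C/C(O[Si](C)(C)C)=C/OCc1ccccc1
F8 | step 8 | 8-(benzyloxy)-5,7-dihydroxy-3-methoxy-2-(2,3,4-trimethoxyphenyl)-4H-chromen-4-one | COc1ccc(-c2oc3c(OCc4ccccc4)c(O)cc(O)c3c(=O)c2OC)c(OC)c1OC
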